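The earlier runs and the new flask were computed with made-up constants; scatter was added.

In this closed, stirred vessel substrate meets reagent, and every reading is of substrate.

| flask | substrate | reagent | time |
|---|---|---|---|
| Tuesday's | 50.0 mM | 75.0 mM |  |
| Friday's | 20.0 mM | 45.0 mM |  |
| Wednesday's | 150 mM | 75.0 mM |  |
| Saturday's | 50.0 mM | 220 mM |  |
| Sunday's | 25.0 mM | 37.0 mM | 5.0 min |

| Tuesday's run: time / min | Tuesday's run: [substrate] / mM | Friday's run: time / min | Friday's run: [substrate] / mM | Wednesday's run: time / min | Wednesday's run: [substrate] / mM | Saturday's run: time / min | Saturday's run: [substrate] / mM |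
|---|---|---|---|---|---|---|---|
| 0.20 | 44.0 | 0.20 | 19.3 | 0.20 | 112.5 | 0.20 | 42.2 |
| 0.38 | 41.1 | 0.38 | 17.7 | 0.38 | 92.5 | 0.38 | 36.0 |
| 0.72 | 33.7 | 0.72 | 15.5 | 0.72 | 66.5 | 0.72 | 28.6 |
| 1.4 | 24.6 | 1.4 | 15.3 | 1.4 | 44.0 | 1.4 | 18.2 |
| 2.6 | 17.9 | 2.6 | 11.5 | 2.6 | 26.1 | 2.6 | 11.8 |
| 5.0 | 8.4 | 5.0 | 7.5 | 5.0 | 12.3 | 5.0 | 4.3 |

(scatter of a reading: 0.8 mM)

- order of the initial rate in [substrate], near the charge of the Tuesday's run, the rate being that where two percent of its substrate are target (one fixed amount of target, the same in the runs compared)
- order of the initial rate in [reagent], near the charge of the Tuesday's run, the rate being that where two percent of its substrate are target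
- substrate in the Sunday's run at 5.0 min, as a share of the substrate charged
- which of these the readings show (two substrates go astray together / the two partners rest in a complex / the product speeds the reaction / the product decays / nothing beyond the main steps)

- Overall: substrate + reagent -> target.
- Constant volume, constant temperature.
- "The second partner" is reagent.
- An order is taken over about fifteen percent of the charge, up and down.

Turn the question round: if substrate left by the cross step with reagent and by nothing else, Wednesday's flask could lose at most its 75.0 mM of reagent. It lost 138 mM, more than that charge. Take the mean loss rate per unit of substrate up to 0.72 min: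

g = ln(c_substrate at start / c_substrate) / t

With one exit through reagent and reagent counted at its charge, g would follow that charge, so Wednesday's g would equal Tuesday's and Saturday's would be 2.93 times it. You read Wednesday's 1.13 min⁻¹ against Tuesday's 0.548 min⁻¹, a ratio of 2.06, and Saturday's 0.776 min⁻¹ gives 1.42. So substrate also pairs with itself:

g = a·c_reagent + b·(mean c_substrate)

Wednesday's mean substrate is 103 mM and Saturday's 38.3 mM. With reagent taken at its charge, these two flasks give, as readings with their scatter,

a = 1.84 M⁻¹ min⁻¹, b = 9.66 M⁻¹ min⁻¹

Control changes hands at the crossing ratio, the c_substrate/c_reagent at which both exits carry equal loss, read here as a/b = 0.191; this is a selectivity factor. At ratio x the cross exit's share of the loss is a/b divided by (a/b + x).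

Sunday's flask starts at x = 0.676, above the crossing, so the cross exit starts with 22.0% of the loss. Holding Sunday's reagent at its charge, an approximation, with p = a·c_reagent = 0.0683 min⁻¹, I integrate:

c_substrate / charge = p·exp(−pt) / (p + b·charge·(1 − exp(−pt))) = 35.1%

If target forms by the cross exit, both orders lie near first.

The forecast gave 1 and 1.05 as orders, 35% (range 31% to 39%) and "two substrates go astray together", holding that “substrate must have a second exit”.

Sunday's flask gives 35.0% of its charge of substrate at 5.0 min; near Tuesday's charge the orders are 1.0 in substrate and 1.1 in reagent, and the readings show that two substrates go astray together.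

    substrate + reagent → target (1.824 M⁻¹ min⁻¹)
    target + reagent → side product (1.278 M⁻¹ min⁻¹)
    2 substrate → homo dimer (5.100 M⁻¹ min⁻¹)

At the same amount of target, Saturday's rate of forming target stands at 3.1 times Tuesday's. Sunday's substrate at 5.0 min is 8.76 mM, so with reagent counted at its charge x is 0.237, still above the crossing, and on that count the cross exit's share of the loss reckons to 44.6%.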